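Its constants are made up; the rest is arithmetic.

The reagent was the charge I followed through these set-ups.

| flask | substrate | reagent | remark | time |
|---|---|---|---|---|
| zeta | 0.10 M | 0.700 equiv | a single well-mixed tank run continuously and read at steady state, 8.0 h in it on average |  |
| eta | 0.10 M (fed, over 6.40 h) | 0.700 equiv | a stirred flask in which substrate is dosed at a steady rate over 6.40 h without added volume, worked up at 8.0 h | 8.0 h |
| beta | 0.10 M | 0.700 equiv (fed, over 6.40 h) | all but reagent at the start; reagent goes in evenly over 6.40 h, the run ends at 8.0 h | 8.0 h |
| theta | 0.10 M | 0.700 equiv | everything together in a closed stirred flask, run for 8.0 h | 8.0 h |

- the set-up with the highest amount of product at the outlet or at the end, in percent of the substrate put in ("none" if the first two lie within 2 percentage points) (zeta / eta / beta / theta / none)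
- amount of product at the outlet or at the end, in percent of the substrate put in, zeta
- amount of product at the outlet or at the end, in percent of the substrate put in, eta
- amount of product at the outlet or at the end, in percent of the substrate put in, beta
- amount of product at the outlet or at the end, in percent of the substrate put in, theta

- the stated concentrations are those of everything mixed, before any reaction; amounts are the same in each set-up
- the feed brings no volume worth counting
- run time (eta): 8.0 h

    intermediate B ⇌ product (K1 = 0.52, k1 = 0.265 /min)
    substrate ⇌ intermediate A (K2 = 0.123, k2 = 0.0374 /min)
    substrate + reagent → intermediate B (k3 = 0.849 /M/min)

At 0.700 equiv, the reagent is the limiting reagent, so I asked how much product each portion of reacted reagent leaves. In theta, intermediate B and product have a relaxation half-life of 0.895 min by their own step, shorter than the 8.0 h of the run. I therefore took the share of reacted reagent standing as product, the equilibrium constant 0.52 over one plus itself, as 34.2%. Product, as a fraction of the substrate charge, is this share times the reagent reacted, so its ceiling was 23.9%.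

Then I turned the question round. A set-up on that ceiling could win clearly if the runner-up left more than 5.85% of the substrate charge as unreacted reagent. In theta, substrate and intermediate A have a relaxation half-life of 2.03 min by their own step, shorter than the 0.19 h half-life of substrate by the reagent step at the charged amounts, so I divided the reagent step's constant by 1.12, which is one plus the equilibrium constant of substrate to intermediate A. Multiplied by the substrate charge and 8.0 h, the run time in theta and the average stay in zeta, it gave 36.3. In theta, the integrated second-order law made the ratio of unreacted reagent to the pool of substrate and intermediate A fall as exp(−10.9), the exponent being that number times the substrate in excess of the reagent. This put theta on the ceiling. In zeta, the steady balance is a quadratic, and its root left 5.10% of the substrate charge as reagent, less than the 5.85% required. So I put zeta at 22.2%, and I committed to none without reckoning eta and beta.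

The forecast gave 22.1% for zeta, 23.9% for eta, 23.7% for beta, 23.9% for theta and none as best, saying “Only the continuous tank falls noticeably short”. The simulation gave 22.1%, 23.9%, 23.7% and 23.9% in that order, and none as best.

Theta stood at 23.9% because of the back reaction of product to intermediate B: the run without that reaction reached 70.0%, a gain of 46 percentage points. Multiplied by the share, that run's 70.0% returned 23.9%. Theta's neighbour with 0.280 equiv of reagent came by the same share to 9.58%, and its run ended at 9.58%.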